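The hour is your unit here, and every amount is a fraction of the substrate charge.

| flask | substrate | partner | temperature | remark | time |
|---|---|---|---|---|---|
| blue | 0.15 M | 2.5 equiv | 10 °C | run made earlier |  |
| gamma | 0.10 M | 2.50 equiv | 10 °C |  | 50 h |
| zeta | 0.10 M | 2.50 equiv |  | at −15 °C until 25 h, from then on at 35 °C | 50 h |
| eta | 0.10 M | 2.50 equiv | 35 °C |  | 50 h |
| theta | 0.10 M | 2.50 equiv | −15 °C |  | 50 h |

blue run (percent of the substrate charged)

| time / h | target / % | substrate / % |
|---|---|---|
| 1.33 | 0 | 98.5 |
| 2.00 | 3.9 | 96.4 |
| 3.00 | 6.3 | 94.6 |
| 5.00 | 8.9 | 94.9 |
| 10.0 | 13.0 | 84.5 |
| 15.0 | 20.6 | 81.4 |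

(scatter of a reading: 1 percentage point)

- the earlier runs were read with a standard deviation of 1 percentage point
- steps that have been proposed: substrate + partner -> target; substrate <-> dormant form; 2 partner -> homo dimer
- the earlier runs do not show what temperature does; that part of a forecast is a guess

- the best flask by amount of target, in percent of the substrate charged; "all alike" if 1.5 percentage points covers them all (gamma / zeta / eta / theta / all alike)
- amount of target at the end, in percent of the substrate charged, gamma
- amount of target at the end, in percent of the substrate charged, zeta
- amount of target at the end, in percent of the substrate charged, eta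
- amount of target at the end, in percent of the substrate charged, theta

Substrate is the reagent charged in the smaller amount, with partner at 2.50 equiv, so write its balance: substrate, target and dormant form add up to the charge. At the last blue reading, after 15.0 h, substrate and target together stand at 102%. That is the charge within a scatter of 1 percentage point per reading, so you can read no dormant form in the blue run.

Now take the hours in which target would claim half of the charge with partner held at its starting strength, the pseudo-first-order view. The last blue reading of 20.6% of target, with its scatter, reads as 45.1 h. I assume this stretches as partner strength falls, and gamma has 0.667 of the blue strength, so gamma comes to 67.6 h, its half-time.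

So the ladder at 10 °C runs from the blue half-time up to gamma's, with dormant form on a higher rung, too slow to read in 15.0 h; homo dimer has no reading at all. Gamma's 50 h is shorter than its half-time, so I commit to 40.1% of target there. The earlier runs do not show what temperature does. If warmth shortens the half-time, eta, with 50 h at 35 °C, should lead zeta, with 25.0 h there.

The forecast names eta as best, with 34% for gamma, lower than my figure, “allowing for partner loss”, then 66% for zeta, 80% for eta and 5% for theta.

The flasks give 28.3% for gamma, 36.2% for zeta, 41.1% for eta and 5.52% for theta, so eta is best. Gamma's target, read the same way, gives a half-time of 104 h, longer than my 67.6 h.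

    substrate + partner → target, rate k1*[substrate]*[partner]^1.5 (k = 1.05 × 10⁻⁴ M⁻¹·⁵ s⁻¹, Ea = 49.0 kJ mol⁻¹)
    substrate ⇌ dormant form (K = 0.330, k = 2.08 × 10⁻⁶ s⁻¹, Ea = 100 kJ mol⁻¹, ΔH = −71.0 kJ mol⁻¹)
    2 partner → homo dimer (k = 4.24 × 10⁻⁵ M⁻¹ s⁻¹, Ea = 79.0 kJ mol⁻¹)
    (constants at 35 °C)

Eta's 41.1% reads as a half-time of 65.5 h by the same reckoning, though eta's partner stands at 17.3% of its own charge at the end. A neighbour of eta is charged with 0.17 M of substrate at the same equivalents, temperature and time, so its starting partner strength is 1.70 times eta's. The reckoning then puts its half-time at 38.5 h, and over 50 h that gives 59.3% of target. The neighbour gives less than that, and its balance closes with 53.6% of target, 36.3% of substrate and 10.2% of dormant form.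

(The readings come from a simulation from invented constants, noise included.)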